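**Plan**
- Retrosynthesis: the twelve O-benzyl groups are cut first, then the interflavan bond C4 (upper unit)–C8 (lower unit), then the 3-O-galloyl ester of the lower unit.
- Ring C of the lower unit is cut at C2–C3. C2 carries the ring oxygen O1 and ring B, so it is the carbonyl carbon of an aryl 3,4,5-tris(benzyloxy)benzoate in disguise; C3–C4 is an allyl group ortho to O1 on ring A (Claisen retron).
- Forward, lower unit: O-allylation and Claisen rearrangement on ring A, esterification of the phenol, then one titanium-mediated carbonyl methylenation/ring-closing metathesis closes ring C as the C2=C3 enol ether. The helpers (carboxyl oxidation level at C2, the extra allyl CH2, the C2=C3 unsaturation) are removed on the way.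
- Hydroboration–oxidation and Dess–Martin oxidation give the flavan-3-one. A Ru-catalysed transfer hydrogenation with dynamic kinetic resolution sets lower C2 and C3 (2R,3R, cis) in one event; the same benzoic acid then supplies the 3-O-gallate.
- Upper unit: C2 and C3 are bought with (−)-epicatechin. Benzylation and DDQ oxidation give a C4 electrophile; TMSOTf coupling with the lower unit sets C4 (4β, trans to C3–OH) by substrate control at C8; hydrogenolysis ends the route.

Key step: step 4

Remark: compounds 1, 5 and 14 are taken as purchasable. The catalyst enantiomer that leads to 12 in step 7 is assigned from the sense of induction that the first run shows.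

Step 1
Reactants: 1 3,5-bis(benzyloxy)phenol
Product: 2 1-(allyloxy)-3,5-bis(benzyloxy)benzene
Conditions: allyl bromide, K2CO3, acetone, reflux
Reagents that add atoms: allyl bromide, C=CCBr
Why: Williamson ether synthesis, the phenoxide being alkylated at oxygen by the allylic bromide (SN2); no stereocenter is formed.

Step 2
Reactants: 2 1-(allyloxy)-3,5-bis(benzyloxy)benzene
Product: 4 2-allyl-3,5-bis(benzyloxy)phenol, via ortho-dienone 3 (not isolated)
Conditions: N,N-diethylaniline, 190 °C
Reagents that add atoms: none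
Why: Aromatic Claisen rearrangement ([3,3]-sigmatropic shift) to one of the two equivalent free ortho positions, followed by tautomerization of the dienone to the phenol, which places the future C4–C3 unit next to the future O1.

Step 3
Reactants: 4 2-allyl-3,5-bis(benzyloxy)phenol; 5 3,4,5-tris(benzyloxy)benzoic acid
Product: 6 2-allyl-3,5-bis(benzyloxy)phenyl 3,4,5-tris(benzyloxy)benzoate
Conditions: DCC, DMAP (cat.), CH2Cl2, 0 °C to rt
Reagents that add atoms: none
Why: Steglich esterification, in which DCC activates acid 5 and DMAP transfers the acyl group to the hindered phenol; this puts C2 and ring B on O1 at the carboxyl oxidation level.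

Step 4
Reactants: 6 2-allyl-3,5-bis(benzyloxy)phenyl 3,4,5-tris(benzyloxy)benzoate
Product: 8 5,7-bis(benzyloxy)-2-[3,4,5-tris(benzyloxy)phenyl]-4H-chromene, via aryl enol ether 7 (not isolated)
Conditions: Tebbe reagent Cp2Ti(μ-Cl)(μ-CH2)AlMe2 (4 equiv), pyridine (cat.), THF, 0 °C to rt, then reflux; aqueous NaOH work-up, basic alumina
Reagents that add atoms: none
Why: The titanium methylidene Cp2Ti=CH2 released from the Tebbe reagent first methylenates the aryl ester carbonyl (oxatitanacyclobutane, then cycloreversion driven by the Ti=O bond) to give enol ether 7; on heating, a second methylidene adds to the terminal allyl olefin, the titanacyclobutane loses ethylene, and the titanium alkylidene now at C3 closes on the enol ether C=CH2 by [2+2] cycloaddition and cycloreversion, which forms C2=C3 and returns Cp2Ti=CH2. The closest known reaction type is the Tebbe-mediated olefinic ester cyclization to cyclic enol ethers (carbonyl olefination followed by ring-closing olefin metathesis), together with ring-closing metathesis of 2-allylphenyl vinyl ethers to 4H-chromenes. Ring C (the 4H-pyran fused to ring A) is closed by this alkylidene–alkene metathesis, a six-membered ring closure in which both new sp2 carbons end inside the ring. No stereocenter is formed; C2 and C3 are left as the two ends of one enol ether double bond, so that both can be set later from this single functional group. The step needs chemoselectivity for the one ester carbonyl and six-ring closure without migration of the allyl double bond into conjugation with ring A (which would lead to a benzofuran); the substrate secures this because the ester is its only carbonyl group, the benzyl ethers are inert to the titanium reagent, the ortho relation of allyl group and ester oxygen on ring A allows only the six-membered ring, and no metal hydride is present to isomerize the olefin.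

Step 5
Reactants: 8 5,7-bis(benzyloxy)-2-[3,4,5-tris(benzyloxy)phenyl]-4H-chromene
Product: 10 rac-(2R*,3S*)-5,7-bis(benzyloxy)-2-[3,4,5-tris(benzyloxy)phenyl]chroman-3-ol, via alkylborane 9 (not isolated)
Conditions: BH3·THF, THF, 0 °C to rt; then NaOH, H2O2, H2O, 0 °C to rt
Reagents that add atoms: hydrogen peroxide, OO
Why: Hydroboration–oxidation of the cyclic enol ether, in which boron adds to C3 (β to O1 and to ring B) and hydrogen to C2 from the same face and the C–B bond is oxidized with retention, so the racemic 2,3-trans alcohol is expected; the step serves only to bring oxygen to C3.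

Step 6
Reactants: 10 rac-(2R*,3S*)-5,7-bis(benzyloxy)-2-[3,4,5-tris(benzyloxy)phenyl]chroman-3-ol
Product: 11 rac-5,7-bis(benzyloxy)-2-[3,4,5-tris(benzyloxy)phenyl]chroman-3-one
Conditions: Dess–Martin periodinane, CH2Cl2, 0 °C to rt
Reagents that add atoms: none
Why: Dess–Martin oxidation of the secondary alcohol to the ketone under near-neutral conditions; C3 becomes sp2 and C2 becomes epimerizable, which the next step exploits.

Step 7
Reactants: 11 rac-5,7-bis(benzyloxy)-2-[3,4,5-tris(benzyloxy)phenyl]chroman-3-one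
Product: 12 (2R,3R)-5,7-bis(benzyloxy)-2-[3,4,5-tris(benzyloxy)phenyl]chroman-3-ol
Conditions: RuCl(TsDPEN)(p-cymene) (cat., ligand enantiomer as required for the 2R,3R alcohol), HCO2H/Et3N (5:2), CH2Cl2, 30 °C
Reagents that add atoms: none
Why: Noyori–Ikariya asymmetric transfer hydrogenation with dynamic kinetic resolution, in which C2 (α to the ketone, benzylic and O-substituted) epimerizes through the enol in the HCO2H/Et3N medium faster than the ketone is reduced, the chiral Ru hydride reduces the (2R)-ketone preferentially and delivers hydride anti to ring B, so that C2 (R) and C3 (R) are set together as the 2,3-cis pair by catalyst control.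

Step 8
Reactants: 12 (2R,3R)-5,7-bis(benzyloxy)-2-[3,4,5-tris(benzyloxy)phenyl]chroman-3-ol; 5 3,4,5-tris(benzyloxy)benzoic acid
Product: 13 (2R,3R)-5,7-bis(benzyloxy)-2-[3,4,5-tris(benzyloxy)phenyl]chroman-3-yl 3,4,5-tris(benzyloxy)benzoate
Conditions: DCC, DMAP, CH2Cl2, rt
Reagents that add atoms: none
Why: Steglich esterification of the C3 alcohol with acid 5; C2 and C3 are not affected.

Step 9
Reactants: 14 (−)-epicatechin
Product: 15 5,7,3',4'-tetra-O-benzyl-(−)-epicatechin
Conditions: BnBr, K2CO3, DMF, 0 °C to rt, under N2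
Reagents that add atoms: benzyl bromide, BrCc1ccccc1
Why: Williamson etherification, in which the four phenols are deprotonated by K2CO3 and benzylated while the less acidic C3 alcohol stays free, and C2 and C3 (bought with 14) are not touched at this temperature.

Step 10
Reactants: 15 5,7,3',4'-tetra-O-benzyl-(−)-epicatechin
Product: 16 (2R,3R,4S)-5,7-bis(benzyloxy)-2-[3,4-bis(benzyloxy)phenyl]-4-(2-ethoxyethoxy)chroman-3-ol
Conditions: DDQ, 2-ethoxyethanol, CH2Cl2, rt
Reagents that add atoms: 2-ethoxyethanol, CCOCCO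
Why: Benzylic oxidation by DDQ, in which hydride abstraction from C4 (made easy by the 5,7-dioxygenated ring A) gives a stabilized cation that 2-ethoxyethanol captures anti to the C3 hydroxyl, so the 3,4-trans (4β) ether is expected.

Step 11
Reactants: 16 (2R,3R,4S)-5,7-bis(benzyloxy)-2-[3,4-bis(benzyloxy)phenyl]-4-(2-ethoxyethoxy)chroman-3-ol; 13 (2R,3R)-5,7-bis(benzyloxy)-2-[3,4,5-tris(benzyloxy)phenyl]chroman-3-yl 3,4,5-tris(benzyloxy)benzoate
Product: 17 dodeca-O-benzyl epicatechin-(4β→8)-epigallocatechin 3-O-gallate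
Conditions: TMSOTf (cat.), 4 Å molecular sieves, CH2Cl2, −78 °C; 13 in excess (2 equiv, the surplus is recovered)
Reagents that add atoms: none
Why: Lewis-acid-promoted Friedel–Crafts-type flavan coupling (SN1 at C4), in which TMSOTf ionizes the 4-alkoxy group and the cation is attacked by C8 of ring A of 13 (favoured over C6 in flavan nucleophiles) from the face anti to the C3 hydroxyl and the 2-aryl group, which sets C4 as 4β by substrate control.

Step 12
Reactants: 17 dodeca-O-benzyl epicatechin-(4β→8)-epigallocatechin 3-O-gallate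
Product: 18 epicatechin-(4β→8)-epigallocatechin 3-O-gallate (CNP0246304.2)
Conditions: H2 (1 atm), Pd(OH)2/C, THF/MeOH/H2O, rt
Reagents that add atoms: none
Why: Catalytic hydrogenolysis of the twelve benzyl ethers over Pd(OH)2/C; the gallate ester, the interflavan bond and the five stereocenters are not affected under neutral conditions at room temperature.

**Compound list**
1 | 3,5-bis(benzyloxy)phenol | Oc1cc(OCc2ccccc2)cc(OCc2ccccc2)c1 | starting material
2 | 1-(allyloxy)-3,5-bis(benzyloxy)benzene | C=CCOc1cc(OCc2ccccc2)cc(OCc2ccccc2)c1 | intermediate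
3 | 6-allyl-3,5-bis(benzyloxy)cyclohexa-2,4-dien-1-one (ortho-dienone, racemic) | O=C1C=C(OCc2ccccc2)C=C(OCc2ccccc2)C1CC=C | intermediate
4 | 2-allyl-3,5-bis(benzyloxy)phenol | Oc1cc(OCc2ccccc2)cc(OCc2ccccc2)c1CC=C | intermediate
5 | 3,4,5-tris(benzyloxy)benzoic acid | OC(=O)c1cc(OCc2ccccc2)c(OCc2ccccc2)c(OCc2ccccc2)c1 | starting material
6 | 2-allyl-3,5-bis(benzyloxy)phenyl 3,4,5-tris(benzyloxy)benzoate | C=CCc1c(OC(=O)c2cc(OCc3ccccc3)c(OCc3ccccc3)c(OCc3ccccc3)c2)cc(OCc2ccccc2)cc1OCc1ccccc1 | intermediate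
7 | 1-[2-allyl-3,5-bis(benzyloxy)phenoxy]-1-[3,4,5-tris(benzyloxy)phenyl]ethene (aryl enol ether) | C=CCc1c(OC(=C)c2cc(OCc3ccccc3)c(OCc3ccccc3)c(OCc3ccccc3)c2)cc(OCc2ccccc2)cc1OCc1ccccc1 | intermediate
8 | 5,7-bis(benzyloxy)-2-[3,4,5-tris(benzyloxy)phenyl]-4H-chromene | C1(c2cc(OCc3ccccc3)c(OCc3ccccc3)c(OCc3ccccc3)c2)=CCc2c(OCc3ccccc3)cc(OCc3ccccc3)cc2O1 | intermediate
9 | rac-[trans-5,7-bis(benzyloxy)-2-[3,4,5-tris(benzyloxy)phenyl]chroman-3-yl]borane (alkylborane, drawn as the monoalkylborane; racemic, one enantiomer drawn) | [BH2][C@H]1Cc2c(OCc3ccccc3)cc(OCc3ccccc3)cc2O[C@@H]1c1cc(OCc2ccccc2)c(OCc2ccccc2)c(OCc2ccccc2)c1 | intermediate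
10 | rac-(2R*,3S*)-5,7-bis(benzyloxy)-2-[3,4,5-tris(benzyloxy)phenyl]chroman-3-ol (2,3-trans; racemic, one enantiomer drawn) | O[C@H]1Cc2c(OCc3ccccc3)cc(OCc3ccccc3)cc2O[C@@H]1c1cc(OCc2ccccc2)c(OCc2ccccc2)c(OCc2ccccc2)c1 | intermediate
11 | rac-5,7-bis(benzyloxy)-2-[3,4,5-tris(benzyloxy)phenyl]chroman-3-one (racemic, C2 labile) | O=C1Cc2c(OCc3ccccc3)cc(OCc3ccccc3)cc2OC1c1cc(OCc2ccccc2)c(OCc2ccccc2)c(OCc2ccccc2)c1 | intermediate
12 | (2R,3R)-5,7-bis(benzyloxy)-2-[3,4,5-tris(benzyloxy)phenyl]chroman-3-ol (penta-O-benzyl-(−)-epigallocatechin, 2,3-cis) | O[C@@H]1Cc2c(OCc3ccccc3)cc(OCc3ccccc3)cc2O[C@@H]1c1cc(OCc2ccccc2)c(OCc2ccccc2)c(OCc2ccccc2)c1 | intermediate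
13 | (2R,3R)-5,7-bis(benzyloxy)-2-[3,4,5-tris(benzyloxy)phenyl]chroman-3-yl 3,4,5-tris(benzyloxy)benzoate (octa-O-benzyl epigallocatechin gallate) | O=C(O[C@@H]1Cc2c(OCc3ccccc3)cc(OCc3ccccc3)cc2O[C@@H]1c1cc(OCc2ccccc2)c(OCc2ccccc2)c(OCc2ccccc2)c1)c1cc(OCc2ccccc2)c(OCc2ccccc2)c(OCc2ccccc2)c1 | intermediate
14 | (−)-epicatechin, (2R,3R) | O[C@@H]1Cc2c(O)cc(O)cc2O[C@@H]1c1ccc(O)c(O)c1 | starting material
15 | 5,7,3',4'-tetra-O-benzyl-(−)-epicatechin, (2R,3R) | O[C@@H]1Cc2c(OCc3ccccc3)cc(OCc3ccccc3)cc2O[C@@H]1c1ccc(OCc2ccccc2)c(OCc2ccccc2)c1 | intermediate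
16 | (2R,3R,4S)-5,7-bis(benzyloxy)-2-[3,4-bis(benzyloxy)phenyl]-4-(2-ethoxyethoxy)chroman-3-ol (4β-ether, 2,3-cis, 3,4-trans) | CCOCCO[C@H]1c2c(OCc3ccccc3)cc(OCc3ccccc3)cc2O[C@H](c2ccc(OCc3ccccc3)c(OCc3ccccc3)c2)[C@@H]1O | intermediate
17 | dodeca-O-benzyl epicatechin-(4β→8)-epigallocatechin 3-O-gallate (upper unit 2R,3R,4R; lower unit 2R,3R) | O=C(O[C@@H]1Cc2c(OCc3ccccc3)cc(OCc3ccccc3)c([C@H]3c4c(OCc5ccccc5)cc(OCc5ccccc5)cc4O[C@H](c4ccc(OCc5ccccc5)c(OCc5ccccc5)c4)[C@@H]3O)c2O[C@@H]1c1cc(OCc2ccccc2)c(OCc2ccccc2)c(OCc2ccccc2)c1)c1cc(OCc2ccccc2)c(OCc2ccccc2)c(OCc2ccccc2)c1 | intermediate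
18 | epicatechin-(4β→8)-epigallocatechin 3-O-gallate (CNP0246304.2) | O=C(O[C@@H]1Cc2c(O)cc(O)c([C@H]3c4c(O)cc(O)cc4O[C@H](c4ccc(O)c(O)c4)[C@@H]3O)c2O[C@@H]1c1cc(O)c(O)c(O)c1)c1cc(O)c(O)c(O)c1 | target

**Step count and risks**
Total step count: 12. Longest linear sequence: 10 steps (steps 1 to 8, then 11 and 12).

Step 4 (key step). The cascade may stop at the acyclic enol ether, the allyl double bond may migrate into conjugation with ring A, or the electron-rich enol ether may hydrolyse on acidic supports. The fallback closes ring C by reductive carbonyl coupling instead of metathesis. It sets out from 6 and comes back at 8. Lemieux–Johnson cleavage of the allyl olefin of 6 (OsO4 cat., NaIO4, 2,6-lutidine, dioxane/H2O) should give 2-[2,4-bis(benzyloxy)-6-{[3,4,5-tris(benzyloxy)benzoyl]oxy}phenyl]acetaldehyde F1. An intramolecular McMurry-type oxo-ester coupling with low-valent titanium (TiCl3, Zn, DME, reflux, high dilution) should then join the aldehyde carbon (C3) to the ester carbon (C2) and give 8.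

Step 7. Reduction may outrun the epimerization at C2, or the catalyst may discriminate the two ketone enantiomers poorly, so that enantio- and diastereocontrol erode. The fallback sets C2 by reagent control at the alkene stage and C3 by substrate control. It sets out from 8 and comes back at 12. Asymmetric hydroboration of 8 with monoisopinocampheylborane IpcBH2 (THF, −25 °C; drawn as derived from (+)-α-pinene, the pinene enantiomer being the one that gives the 2R alcohol) should give isopinocampheyl[(2S,3S)-5,7-bis(benzyloxy)-2-[3,4,5-tris(benzyloxy)phenyl]chroman-3-yl]borane F2. Oxidation in the same flask (NaOH, H2O2) should give (2R,3S)-5,7-bis(benzyloxy)-2-[3,4,5-tris(benzyloxy)phenyl]chroman-3-ol F3. Dess–Martin oxidation (CH2Cl2, 0 °C, product used at once) should give (2R)-5,7-bis(benzyloxy)-2-[3,4,5-tris(benzyloxy)phenyl]chroman-3-one F4 with C2 intact. Reduction with LiBH(s-Bu)3 (THF, −78 °C), hydride entering anti to ring B, should give the 2,3-cis alcohol 12.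

Step 11. The electrophile may condense with its own ring A (oligomer formation), attack may occur in part at C6 of 13, and conversion may be low with the acylated nucleophile. The fallback caps C8 of the upper unit with bromine. It sets out from 15 and comes back at 18. Bromination of 15 (NBS, CH2Cl2, −78 °C to rt) should give 8-bromo-5,7,3',4'-tetra-O-benzyl-(−)-epicatechin F5. DDQ and 2-ethoxyethanol (CH2Cl2, rt) should give (2R,3R,4S)-5,7-bis(benzyloxy)-2-[3,4-bis(benzyloxy)phenyl]-8-bromo-4-(2-ethoxyethoxy)chroman-3-ol F6. Coupling with 13 (TMSOTf, CH2Cl2, −78 °C) should give 8-bromo-dodeca-O-benzyl epicatechin-(4β→8)-epigallocatechin 3-O-gallate F7. Hydrogenolysis (H2, Pd(OH)2/C, Et3N, THF/MeOH/H2O) should remove the bromine together with the benzyl groups and give 18.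

Further compounds
F1 | step 4 | 2-[2,4-bis(benzyloxy)-6-{[3,4,5-tris(benzyloxy)benzoyl]oxy}phenyl]acetaldehyde | O=CCc1c(OC(=O)c2cc(OCc3ccccc3)c(OCc3ccccc3)c(OCc3ccccc3)c2)cc(OCc2ccccc2)cc1OCc1ccccc1
F2 | step 7 | isopinocampheyl[(2S,3S)-5,7-bis(benzyloxy)-2-[3,4,5-tris(benzyloxy)phenyl]chroman-3-yl]borane | C[C@H]1[C@H](B[C@H]2Cc3c(OCc4ccccc4)cc(OCc4ccccc4)cc3O[C@@H]2c2cc(OCc3ccccc3)c(OCc3ccccc3)c(OCc3ccccc3)c2)C[C@@H]2C[C@H]1C2(C)C
F3 | step 7 | (2R,3S)-5,7-bis(benzyloxy)-2-[3,4,5-tris(benzyloxy)phenyl]chroman-3-ol (single enantiomer, 2,3-trans) | O[C@H]1Cc2c(OCc3ccccc3)cc(OCc3ccccc3)cc2O[C@@H]1c1cc(OCc2ccccc2)c(OCc2ccccc2)c(OCc2ccccc2)c1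
F4 | step 7 | (2R)-5,7-bis(benzyloxy)-2-[3,4,5-tris(benzyloxy)phenyl]chroman-3-one | O=C1Cc2c(OCc3ccccc3)cc(OCc3ccccc3)cc2O[C@@H]1c1cc(OCc2ccccc2)c(OCc2ccccc2)c(OCc2ccccc2)c1
F5 | step 11 | 8-bromo-5,7,3',4'-tetra-O-benzyl-(−)-epicatechin | O[C@@H]1Cc2c(OCc3ccccc3)cc(OCc3ccccc3)c(Br)c2O[C@@H]1c1ccc(OCc2ccccc2)c(OCc2ccccc2)c1
F6 | step 11 | (2R,3R,4S)-5,7-bis(benzyloxy)-2-[3,4-bis(benzyloxy)phenyl]-8-bromo-4-(2-ethoxyethoxy)chroman-3-ol | CCOCCO[C@H]1c2c(OCc3ccccc3)cc(OCc3ccccc3)c(Br)c2O[C@H](c2ccc(OCc3ccccc3)c(OCc3ccccc3)c2)[C@@H]1O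
F7 | step 11 | 8-bromo-dodeca-O-benzyl epicatechin-(4β→8)-epigallocatechin 3-O-gallate (bromine on C8 of the upper unit) | O=C(O[C@@H]1Cc2c(OCc3ccccc3)cc(OCc3ccccc3)c([C@H]3c4c(OCc5ccccc5)cc(OCc5ccccc5)c(Br)c4O[C@H](c4ccc(OCc5ccccc5)c(OCc5ccccc5)c4)[C@@H]3O)c2O[C@@H]1c1cc(OCc2ccccc2)c(OCc2ccccc2)c(OCc2ccccc2)c1)c1cc(OCc2ccccc2)c(OCc2ccccc2)c(OCc2ccccc2)c1
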